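**The vessel.** Your vessel is closed, stirred and isothermal. One catalyst in it serves two substrates, and both cycles consume the coupling partner, so target and second product share one charge of it.

starting material 0.10 M; second substrate 2.00 equiv; coupling partner 1.05 equiv; free catalyst 10 mol%; time 5.0 h

    second substrate + free catalyst ⇌ catalyst intermediate B (K1 = 2.9 L mol⁻¹, k1 = 0.16 L mol⁻¹ s⁻¹)
    starting material + free catalyst ⇌ catalyst intermediate A (K2 = 2700 L mol⁻¹, k2 = 0.13 L mol⁻¹ s⁻¹)
    coupling partner + catalyst intermediate A → free catalyst + target (k3 = 0.13 L mol⁻¹ s⁻¹)
    coupling partner + catalyst intermediate B → free catalyst + second product (k4 = 0.15 L mol⁻¹ s⁻¹)
    crystals ⇌ target, rate k5*(cs5 - [target]) while solid is left; crystals form when [target] > cs5 (cs5 = 35 mM, k5 = 0.035 s⁻¹)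

- for target the crystals are counted in
- as a solid, counted per litre of solution: crystals
- the reaction counts as stopped when no species that holds the starting material changes by six tenths of a point or more over the second half of the time
- what has gone from starting material into another species counts as reacted, even if it can come back
- run time (flask): 5.0 h

- at 5.0 h, what has stopped the reaction, if anything has (the coupling partner has run out first / no working catalyst is left / all of the starting material has reacted / it is still moving / forward and back rates have come level)
- conversion of starting material at 5.0 h
- amount of target at 5.0 h, in percent of the starting material charged
- amount of catalyst intermediate A at 5.0 h, in percent of the starting material charged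

**Opening rates.** I reckon with rates on free catalyst. At the start, the forward binding of starting material runs at 0.41 of that of second substrate, which favours second product. But binding doesn't yet spend partner. Catalyst intermediate B falls back at 3.31 min⁻¹ and goes on with partner at 0.945 min⁻¹, so its channel is slowed by a factor of 4.50. Catalyst intermediate A falls back far more slowly than it goes on, so its channel keeps its opening rate.

**The split.** Take the opening rate of target over that of second product, a selectivity factor, and call it the split: 1.83. Both parts drift as the charges fall, and I assume here that the drifts cancel.

**The end.** With that split, 64.7 % of the partner goes to target, which gives 67.9 % of the starting material charged. Catalyst intermediate A can hold up to 10.0 % more, so I expect about 77.9 % conversion. Steps 2 and 3 have equal constants, so once less partner than starting material remains, I expect catalyst intermediate A to become the resting state. I then expect the partner, the limiting reagent, to decay with a half-life of 0.148 h, which is short against 5.0 h.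

**The forecast.** The forecast, above my target figure, gives "the coupling partner has run out first", 83 % conversion, 73.5 % target and 9.7 % catalyst intermediate A, with the competing cycle “taking roughly a third or less of it”.

**The result.** The simulation of this flask gives "the coupling partner has run out first", with 83.1 % conversion, 73.4 % target and 9.68 % catalyst intermediate A. In this flask the partner stands at 0 % of its charge after 2.50 h.

**The neighbour.** This flask ends with second product at 31.6 % of the starting material charged, so target over second product, summed over the run, reads 2.33. That is above my opening 1.83, so the drifts did not cancel. Now take the neighbour flask with 0.040 M of starting material, its equivalents held. The binding ratio stays, but the partner step slows, so the factor becomes 9.76 and the split 3.96. That reckons 83.8 % target. That neighbour flask gives 85.1 %, and its target over second product, summed over the run, reads 4.33.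

The rate constants were chosen freely.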